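How much of the solid substrate in this flask has reacted by 12 min, and what is the pH then?

| flask | solid substrate | acid | remark | time |
|---|---|---|---|---|
| south-west | 0.010 M | 0.20 mM | run made earlier |  |
| north | 0.040 M | 0.20 mM | run made earlier |  |
| west | 0.020 M | 0.10 mM | run made earlier |  |
| flask | 0.020 M | 0.200 mM |  | 12 min |

- south-west (time / min: solid substrate / %, target / %): 1.50: 98.2, 1.6; 3.00: 97.0, 2.9; 5.00: 94.0, 5.3; 6.00: 93.0, 7.4; 8.00: 91.1, 8.3; 10.0: 88.8, 11.1; 12.0: 86.3, 13.4
- north (time / min: solid substrate / %, target / %): 1.00: 99.8, 0.5; 1.33: 99.5, 0; 2.00: 98.7, 0.5; 3.00: 99.3, 1.6; 5.00: 99.5, 1.3; 8.00: 97.1, 2.4; 12.0: 96.8, 3.5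
- west (time / min: solid substrate / %, target / %): 2.50: 98.9, 1.5; 5.00: 96.9, 2.5; 8.00: 95.0, 4.6; 10.0: 94.3, 5.1; 12.0: 93.8, 6.5

(scatter of a reading: 0.5 percentage points)

- part of the solid substrate that has reacted (what has only dissolved counts as not reacted) at 12 min
- pH of the solution at 12 min

- acid is the free proton; pH is minus the decimal logarithm of its molar concentration
- solid substrate is a solid; its amount is given per volume of the solution
- the numbers in the tables scatter with a standard deviation of 0.5 percentage points
- on the list of suspects stand: starting material + acid -> weak acid + acid + target; weak acid <-> conjugate base + acid; starting material -> weak acid + target; weak acid + target -> side product; solid substrate <-> starting material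
- at the start none of the solid substrate is in solution
- what has only dissolved of solid substrate counts as not reacted

- Start the ledger from the limiting reagent, solid substrate, and count its loss in mM rather than in percent. Call F the millimoles per litre lost each minute, a zero-order loss rate.
- By their last readings, the south-west run lost 0.114 mM min⁻¹, the north run 0.107 mM min⁻¹ and the west run, on 0.10 mM acid, 0.103 mM min⁻¹. Charges from 0.010 M to 0.040 M leave F nearly unmoved, so I take the mean, 0.108 mM min⁻¹.
- The south-west line reads straight: that run had lost half of its 12.0 min loss by 6.00 min.
- The credit side closes within the scatter, since solid substrate plus target ends at 99.7% in the south-west run and 100% in the north run.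
- For this flask, F times 12 min is 1.30 mM out of 0.020 M, so I commit to 6.48% reacted.
- On the list of suspects that loss gives weak acid, but no run reads a pH. I bracket it between 3.7, with the weak acid undissociated, and 2.8, with the weak acid fully dissociated.
- The forecast gave 6.7% (6% to 7.4%) and pH 3.4 (2.9 to 3.7), holding that “the rate does not depend on the solid charged”.
- The flask gives pH 3.55 and 6.80% reacted, the latter 0.32 percentage points above my figure.

    starting material + acid → weak acid + acid + target (k = 10900 M⁻¹ s⁻¹)
    weak acid ⇌ conjugate base + acid, settled at all times (K = 2.00 × 10⁻⁵ M)
    starting material → weak acid + target (k = 0.0637 min⁻¹)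
    weak acid + target → side product (k = 14.1 M⁻¹ min⁻¹)
    solid substrate ⇌ starting material, rate k5*(cs5 - [starting material]) while solid is left; crystals form when [starting material] > cs5 (solubility = 0.860 mM, k = 0.132 min⁻¹)

- At 12.0 min in this flask, starting material has a half-life of 0.22 s by the acid step, far shorter than 11 min by the uncatalysed step, and it stands at 0% beside 93.2% of solid substrate. The rate at which it is made over the rate at which it is used up, each step taken net, stands at 1.00.
- Read at 50 min, the same flask should have lost 27.0% by F. The computed result is 28.4%, with 72% of the solid substrate still there, solid or dissolved.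

The data come from a simulation with constants of no real substance, noise included.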